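The pyran ring of the top flavan unit is disconnected into a diaryl ketone (its ring A fluorinated at C8a, joined through the future C4 to C8 of the middle unit) and a chiral two-carbon C2–C3 piece. In one operation, a configurationally defined dilithio hydroxy-carbamate adds through C3 to the ketone carbon, and its C2 alkoxide displaces fluoride at C8a. This exploits C4 lying between two phloroglucinol-type A rings (ketone first, cation later, reduced anti to O3 to give the all-cis ring) and C8a being meta to the C5 and C7 oxygens. The mirror-image annulation builds the middle unit; the bottom unit comes from an aldehyde by the stepwise silyl-ether variant.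

Key step: step 16

Remark: the structure is read as top and bottom units 2S,3S, middle unit 2R,3R, each interflavan bond cis to O3 of its own unit, and the bottom 4-OH trans to its 3-OH; intermediates named "both C4 epimers" carry no stereo mark at that carbon on purpose, because a later step converges them.

Step 1
Reactants: 1 1,3,5-trifluorobenzene
Product: 2 1,3-bis(benzyloxy)-5-fluorobenzene
Conditions: BnOH (2.05 equiv), NaH (2.2 equiv), NMP, 0 → 100 °C
Reagents that add atoms: benzyl alcohol, OCc1ccccc1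
Why: Two successive SNAr displacements of fluoride by benzyloxide should stop at the monofluoride, because each alkoxy group deactivates the ring further.

Step 2
Reactants: 2 1,3-bis(benzyloxy)-5-fluorobenzene
Product: 4 2,4-bis(benzyloxy)-6-fluorobenzaldehyde, via aryllithium 3 (not isolated)
Conditions: n-BuLi, THF, −78 °C; then DMF, −78 → 0 °C; H2O
Reagents that add atoms: N,N-dimethylformamide, CN(C)C=O
Why: Directed ortho-lithiation should take place at the CH flanked by fluorine and a benzyloxy group, and the aryllithium is formylated by DMF.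

Step 3
Reactants: 4 2,4-bis(benzyloxy)-6-fluorobenzaldehyde
Product: 5 methyl 2,4-bis(benzyloxy)-6-fluorobenzoate
Conditions: I2 (1.3 equiv), KOH (2.6 equiv), MeOH/THF, 0 °C
Reagents that add atoms: methanol, CO
Why: In this oxidative esterification the methyl hemiacetal of the aldehyde is oxidised by hypoiodite to the ester, and at 0 °C neither iodination of the acyl-deactivated ring nor displacement of fluoride by methoxide should compete.

Step 4
Reactants: 6 1-[4-(benzyloxy)phenyl]-2-bromoethan-1-one
Product: 7 2-[4-(benzyloxy)phenyl]-2-oxoethyl N,N-diisopropylcarbamate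
Conditions: i-Pr2NH, CO2 (1 atm), Cs2CO3, Bu4NI, DMF, rt
Reagents that add atoms: diisopropylamine, CC(C)NC(C)C; carbon dioxide, O=C=O
Why: The cesium carbamate formed from the amine and CO2 should be O-alkylated by the reactive phenacyl bromide (SN2, three-component carbamate synthesis).

Step 5
Reactants: 7 2-[4-(benzyloxy)phenyl]-2-oxoethyl N,N-diisopropylcarbamate
Product: 8 (S)-2-[4-(benzyloxy)phenyl]-2-hydroxyethyl N,N-diisopropylcarbamate
Conditions: RuCl(p-cymene)[(R,R)-TsDPEN] (1 mol%), HCO2H/Et3N (5:2), CH2Cl2, 30 °C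
Reagents that add atoms: none
Why: Asymmetric transfer hydrogenation of the α-oxygenated aryl ketone with the (R,R) catalyst, which gives R carbinols from aryl methyl ketones, should give the S carbinol here in the same spatial sense, because CH2O outranks aryl.

Step 6
Reactants: 7 2-[4-(benzyloxy)phenyl]-2-oxoethyl N,N-diisopropylcarbamate
Product: 9 (R)-2-[4-(benzyloxy)phenyl]-2-hydroxyethyl N,N-diisopropylcarbamate
Conditions: RuCl(p-cymene)[(S,S)-TsDPEN] (1 mol%), HCO2H/Et3N (5:2), CH2Cl2, 30 °C
Reagents that add atoms: none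
Why: The mirror-image catalyst should give the R carbinol by the same asymmetric transfer hydrogenation.

Step 7
Reactants: 8 (S)-hydroxy carbamate
Product: 10 (S)-2-[4-(benzyloxy)phenyl]-2-[(tert-butyldimethylsilyl)oxy]ethyl N,N-diisopropylcarbamate
Conditions: TBSCl, imidazole, DMF, rt
Reagents that add atoms: tert-butyldimethylsilyl chloride, CC(C)(C)[Si](C)(C)Cl
Why: Standard silylation of the secondary benzylic alcohol, which leaves the stereocenter untouched and masks the hydroxyl for the lithiation of step 8.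

Step 8
Reactants: 10 (S)-silyl ether; 4 2,4-bis(benzyloxy)-6-fluorobenzaldehyde
Product: 14 (2S,3S)-5,7-bis(benzyloxy)-2-[4-(benzyloxy)phenyl]-4-hydroxy-3,4-dihydro-2H-chromen-3-yl N,N-diisopropylcarbamate (2,3-cis, both C4 epimers), via lithiated silyl ether 11 (not isolated), via lithium alkoxide 12 (not isolated), via open-chain diol 13 (not isolated)
Conditions: 10 (1.3 equiv), s-BuLi (1.25 equiv), (−)-sparteine (1.3 equiv), Et2O, −78 °C; then 4, THF, −78 °C; then Bu4NF (1 M in THF, 1.5 equiv), −78 °C → rt; then KOt-Bu (4 equiv), DMPU, 45 °C; H2O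
Reagents that add atoms: none
Why: Reactions of known type are run in one flask for this first unit: the (−)-sparteine complex of s-BuLi removes the pro-S hydrogen next to the carbamate oxygen (sparteine-mediated carbamate lithiation; the carbamate-bound base should reach this hydrogen faster than the benzylic ones, and the chelated carbanion should not expel the β-silyloxy group at −78 °C), the carbanion adds to aldehyde 4 with retention and so sets C3, fluoride removes the silyl group, and the potassium C2 alkoxide closes the pyran ring by intramolecular SNAr at C8a, with C2 coming from 8 and C4 left as both epimers for step 10.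

Step 9
Reactants: 14 bottom-unit flavan-4-ol (both C4 epimers)
Product: 15 8-bromo derivative of 14 (both C4 epimers)
Conditions: NBS (1.0 equiv), CH2Cl2, −78 °C
Reagents that add atoms: N-bromosuccinimide, O=C1CCC(=O)N1Br
Why: Electrophilic bromination of the 5,7-dialkoxychroman should go to C8, which is less crowded than C6 between two benzyloxy groups; the bromide blocks C8 during step 10 and is the handle for step 11.

Step 10
Reactants: 15 8-bromo flavan-4-ol (both C4 epimers)
Product: 16 (2S,3S,4R)-4,5,7-tris(benzyloxy)-2-[4-(benzyloxy)phenyl]-8-bromo-3,4-dihydro-2H-chromen-3-yl N,N-diisopropylcarbamate (2,3-cis, 3,4-trans)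
Conditions: BnOH (10 equiv), camphorsulfonic acid (0.1 equiv), CH2Cl2, 0 °C
Reagents that add atoms: benzyl alcohol, OCc1ccccc1
Why: SN1 etherification is stereoconvergent: both C4 epimers give the same benzylic cation, which benzyl alcohol should capture anti to the C3 carbamate, as in known C4 solvolyses of 2,3-cis flavan-3-ol derivatives.

Step 11
Reactants: 16 bottom-unit bromide; 5 methyl 2,4-bis(benzyloxy)-6-fluorobenzoate
Product: 18 bottom-unit diaryl ketone (16 with Br at C8 replaced by a 2,4-bis(benzyloxy)-6-fluorobenzoyl group), via aryllithium 17 (not isolated)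
Conditions: n-BuLi (1.05 equiv), THF, −78 °C; then added to 5 (2 equiv), THF, −78 → −20 °C; H2O
Reagents that add atoms: none
Why: Bromine–lithium exchange and acylation of the aryllithium by the ester should stop at the ketone, because the tetra-ortho-substituted benzophenone cannot take up a second crowded aryllithium.

Step 12
Reactants: 9 (R)-hydroxy carbamate; 18 bottom-unit diaryl ketone
Product: 21 dimer carbinol (bottom unit as in 16; its C8 bonded to C4 of a 4-hydroxy-5,7-bis(benzyloxy)-2-[4-(benzyloxy)phenyl]chroman-3-yl N,N-diisopropylcarbamate with C2 R and O3 cis to the C2 aryl; both C4 epimers of this middle unit), via dilithio carbamate 19 (not isolated), via dilithium alkoxide 20 (not isolated)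
Conditions: 9 (1.3 equiv), s-BuLi (2.6 equiv), (+)-sparteine (1.4 equiv), Et2O, −78 °C; then 18, THF, −78 → −40 °C; then KOt-Bu, DMPU, −40 → 45 °C; H2O
Reagents that add atoms: none
Why: Proposed new method: the hydroxyl of 9 is first turned into its lithium alkoxide, a poor leaving group that should not be lost by β-elimination, so the second equivalent of s-BuLi bound to (+)-sparteine can remove the pro-R hydrogen next to the carbamate oxygen; the carbanion adds with retention to the non-enolisable ketone of 18 (C3 set, C4 carbinol as both epimers, fixed in step 13) and, after exchange to potassium, the C2 alkoxide closes the pyran ring by displacing the only fluoride in a six-membered addition–elimination closure; the closest known reactions are the sparteine-mediated lithiation–carbonyl addition of O-alkyl carbamates, run in its silyl-protected form in step 8, and the alkoxide SNAr closure of flavan pyran rings.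

Step 13
Reactants: 21 dimer carbinol (both C4 epimers of the middle unit)
Product: 22 protected dimer (21 with H in place of OH at C4 of the middle unit; middle unit 2R,3R,4S, the bottom-unit aryl cis to O3 and to the C2 aryl)
Conditions: Et3SiH (5 equiv), CF3CO2H (3 equiv), CH2Cl2, −40 °C
Reagents that add atoms: none
Why: In this ionic hydrogenation both carbinol epimers ionise to one doubly benzylic cation, which the silane should reduce from the face anti to the C3 carbamate and the C2 aryl group (all-cis middle unit), while the far less ionisable secondary C4 benzyl ether of the bottom unit should survive.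

Step 14
Reactants: 22 protected dimer
Product: 23 dimer bromide (22 with Br at C8 of the middle unit)
Conditions: NBS (1.0 equiv), CH2Cl2, −78 °C
Reagents that add atoms: N-bromosuccinimide, O=C1CCC(=O)N1Br
Why: C8 of the chain-end unit, between O1 and one benzyloxy group, should be the most accessible arene position for electrophilic bromination, since both C6 positions lie between two benzyloxy groups.

Step 15
Reactants: 23 dimer bromide; 5 methyl 2,4-bis(benzyloxy)-6-fluorobenzoate
Product: 25 dimer diaryl ketone (23 with Br replaced by a 2,4-bis(benzyloxy)-6-fluorobenzoyl group), via aryllithium 24 (not isolated)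
Conditions: n-BuLi (1.05 equiv), THF, −78 °C; then added to 5 (2 equiv), THF, −78 → −20 °C; H2O
Reagents that add atoms: none
Why: Bromine–lithium exchange and ester acylation as in step 11; the doubly benzylic C4–H of the middle unit is too crowded to be deprotonated at −78 °C.

Step 16
Reactants: 8 (S)-hydroxy carbamate; 25 dimer diaryl ketone
Product: 28 trimer carbinol (dimer as in 22; C8 of the middle unit bonded to C4 of a 4-hydroxy-5,7-bis(benzyloxy)-2-[4-(benzyloxy)phenyl]chroman-3-yl N,N-diisopropylcarbamate with C2 S and O3 cis to the C2 aryl; both C4 epimers of this top unit), via dilithio carbamate 26 (not isolated), via dilithium alkoxide 27 (not isolated)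
Conditions: 8 (1.3 equiv), s-BuLi (2.6 equiv), (−)-sparteine (1.4 equiv), Et2O, −78 °C; then 25, THF, −78 → −40 °C; then KOt-Bu, DMPU, −40 → 45 °C; H2O
Reagents that add atoms: none
Why: Proposed new method: alkoxide formation and (−)-sparteine-directed removal of the pro-S hydrogen next to the carbamate oxygen give dilithio species 26, whose carbanion adds to the non-enolisable ketone carbon of 25 (C3–C4 bond), after which the C2 alkoxide, made more reactive by exchange to potassium, attacks C8a and expels fluoride (O1–C8a bond). The closest known reaction types are the sparteine-mediated lithiation–carbonyl addition of O-alkyl carbamates and the alkoxide SNAr closure of flavan pyran rings on 3,5-dialkoxyfluoroarenes, run stepwise through a silyl ether in step 8; their union with a free alkoxide next to the carbanion is the new element. The pyran ring closes in a six-membered exo mode by addition–elimination at the aromatic carbon C8a. C2 (S) is carried in from 8, C3 is fixed by the diamine-controlled lithiation and its retentive trapping, and C4 arises as both carbinol epimers, which is harmless because step 17 converts both into one cation. The step needs carbon-before-oxygen reactivity of 26 and closure only through O1: the ketone has no acidic hydrogen, O3 is blocked as the carbamate, the C4 alkoxide could only form a four-membered ring, and ring A of the top unit carries the only fluorine.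

Step 17
Reactants: 28 trimer carbinol (both C4 epimers of the top unit)
Product: 29 protected trimer (28 with H in place of OH at C4 of the top unit; top unit 2S,3S,4R, the middle-unit aryl cis to O3 and to the C2 aryl)
Conditions: Et3SiH (5 equiv), CF3CO2H (3 equiv), CH2Cl2, −40 °C
Reagents that add atoms: none
Why: As in step 13, ionic hydrogenation through the common doubly benzylic C4 cation should deliver hydride anti to the C3 carbamate and the C2 aryl group, giving the all-cis top unit from both epimers.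

Step 18
Reactants: 29 protected trimer
Product: 30 deca-O-benzyl trimer triol (29 with the three carbamates replaced by free C3 hydroxyls)
Conditions: LiAlH4 (excess), THF, reflux; aqueous work-up
Reagents that add atoms: none
Why: Hydride reduction cleaves the three N,N-diisopropylcarbamates to the C3 alcohols without touching the benzyl ethers or any stereocenter.

Step 19
Reactants: 30 deca-O-benzyl trimer triol
Product: 31 target trimer (CNP0159291.1)
Conditions: H2 (1 atm), Pd(OH)2 on carbon, THF/MeOH, rt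
Reagents that add atoms: none
Why: Hydrogenolysis under neutral conditions should remove the nine aryl benzyl ethers and the C4 benzyl ether of the bottom unit (cleavage of the O–CH2Ph bond, C4 configuration retained).

Compound list
1 | 1,3,5-trifluorobenzene | Fc1cc(F)cc(F)c1 | starting material
2 | 1,3-bis(benzyloxy)-5-fluorobenzene | Fc1cc(OCc2ccccc2)cc(OCc2ccccc2)c1 | intermediate
3 | [2,4-bis(benzyloxy)-6-fluorophenyl]lithium | [Li]c1c(F)cc(OCc2ccccc2)cc1OCc1ccccc1 | intermediate
4 | 2,4-bis(benzyloxy)-6-fluorobenzaldehyde | O=Cc1c(F)cc(OCc2ccccc2)cc1OCc1ccccc1 | intermediate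
5 | methyl 2,4-bis(benzyloxy)-6-fluorobenzoate | COC(=O)c1c(F)cc(OCc2ccccc2)cc1OCc1ccccc1 | intermediate
6 | 1-[4-(benzyloxy)phenyl]-2-bromoethan-1-one | O=C(CBr)c1ccc(OCc2ccccc2)cc1 | starting material
7 | 2-[4-(benzyloxy)phenyl]-2-oxoethyl N,N-diisopropylcarbamate | CC(C)N(C(C)C)C(=O)OCC(=O)c1ccc(OCc2ccccc2)cc1 | intermediate
8 | (S)-2-[4-(benzyloxy)phenyl]-2-hydroxyethyl N,N-diisopropylcarbamate | O[C@H](COC(=O)N(C(C)C)C(C)C)c1ccc(OCc2ccccc2)cc1 | intermediate
9 | (R)-2-[4-(benzyloxy)phenyl]-2-hydroxyethyl N,N-diisopropylcarbamate | O[C@@H](COC(=O)N(C(C)C)C(C)C)c1ccc(OCc2ccccc2)cc1 | intermediate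
10 | (S)-2-[4-(benzyloxy)phenyl]-2-[(tert-butyldimethylsilyl)oxy]ethyl N,N-diisopropylcarbamate | CC(C)(C)[Si](C)(C)O[C@H](COC(=O)N(C(C)C)C(C)C)c1ccc(OCc2ccccc2)cc1 | intermediate
11 | lithio derivative of 10 (lithium in place of the pro-S hydrogen at the carbamate carbon) | CC(C)(C)[Si](C)(C)O[C@H]([C@H]([Li])OC(=O)N(C(C)C)C(C)C)c1ccc(OCc2ccccc2)cc1 | intermediate
12 | open-chain lithium alkoxide from 11 and 4 (O-silyl at C2; both epimers at the new carbinol carbon) | CC(C)(C)[Si](C)(C)O[C@H]([C@@H](OC(=O)N(C(C)C)C(C)C)C(O[Li])c1c(F)cc(OCc2ccccc2)cc1OCc1ccccc1)c1ccc(OCc2ccccc2)cc1 | intermediate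
13 | open-chain diol from 12 after loss of the silyl group (both epimers at the carbinol carbon next to the fluoroarene) | O[C@H]([C@@H](OC(=O)N(C(C)C)C(C)C)C(O)c1c(F)cc(OCc2ccccc2)cc1OCc1ccccc1)c1ccc(OCc2ccccc2)cc1 | intermediate
14 | (2S,3S)-5,7-bis(benzyloxy)-2-[4-(benzyloxy)phenyl]-4-hydroxy-3,4-dihydro-2H-chromen-3-yl N,N-diisopropylcarbamate, 2,3-cis, both C4 epimers | OC1c2c(OCc3ccccc3)cc(OCc3ccccc3)cc2O[C@@H](c2ccc(OCc3ccccc3)cc2)[C@H]1OC(=O)N(C(C)C)C(C)C | intermediate
15 | 8-bromo derivative of 14, both C4 epimers | OC1c2c(OCc3ccccc3)cc(OCc3ccccc3)c(Br)c2O[C@@H](c2ccc(OCc3ccccc3)cc2)[C@H]1OC(=O)N(C(C)C)C(C)C | intermediate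
16 | (2S,3S,4R)-4,5,7-tris(benzyloxy)-2-[4-(benzyloxy)phenyl]-8-bromo-3,4-dihydro-2H-chromen-3-yl N,N-diisopropylcarbamate (2,3-cis, 3,4-trans) | c1ccccc1CO[C@@H]1c2c(OCc3ccccc3)cc(OCc3ccccc3)c(Br)c2O[C@@H](c2ccc(OCc3ccccc3)cc2)[C@H]1OC(=O)N(C(C)C)C(C)C | intermediate
17 | 8-lithio analogue of 16 | c1ccccc1CO[C@@H]1c2c(OCc3ccccc3)cc(OCc3ccccc3)c([Li])c2O[C@@H](c2ccc(OCc3ccccc3)cc2)[C@H]1OC(=O)N(C(C)C)C(C)C | intermediate
18 | bottom-unit diaryl ketone: 16 with a 2,4-bis(benzyloxy)-6-fluorobenzoyl group at C8 in place of Br | c1ccccc1CO[C@@H]1c2c(OCc3ccccc3)cc(OCc3ccccc3)c(C(=O)c3c(F)cc(OCc4ccccc4)cc3OCc3ccccc3)c2O[C@@H](c2ccc(OCc3ccccc3)cc2)[C@H]1OC(=O)N(C(C)C)C(C)C | intermediate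
19 | dilithio species of 9 (lithium alkoxide at C2; lithium in place of the pro-R hydrogen at the carbamate carbon) | [Li]O[C@@H]([C@@H]([Li])OC(=O)N(C(C)C)C(C)C)c1ccc(OCc2ccccc2)cc1 | intermediate
20 | open-chain dilithium dialkoxide from 19 and 18 (both epimers at the tertiary carbinol carbon) | c1ccccc1CO[C@@H]1c2c(OCc3ccccc3)cc(OCc3ccccc3)c(C(O[Li])(c3c(F)cc(OCc4ccccc4)cc3OCc3ccccc3)[C@@H](OC(=O)N(C(C)C)C(C)C)[C@H](O[Li])c3ccc(OCc4ccccc4)cc3)c2O[C@@H](c2ccc(OCc3ccccc3)cc2)[C@H]1OC(=O)N(C(C)C)C(C)C | intermediate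
21 | dimer carbinol: bottom unit of 16 joined at C8 to C4 of a middle unit (4-hydroxy, 5,7-bis(benzyloxy), 2-[4-(benzyloxy)phenyl], 3-O-carbamate; C2 R, O3 cis to the C2 aryl; both C4 epimers) | c1ccccc1CO[C@@H]1c2c(OCc3ccccc3)cc(OCc3ccccc3)c(C3(O)c4c(OCc5ccccc5)cc(OCc5ccccc5)cc4O[C@H](c4ccc(OCc5ccccc5)cc4)[C@@H]3OC(=O)N(C(C)C)C(C)C)c2O[C@@H](c2ccc(OCc3ccccc3)cc2)[C@H]1OC(=O)N(C(C)C)C(C)C | intermediate
22 | protected dimer: 21 with H at C4 of the middle unit; middle unit 2R,3R,4S, all-cis | c1ccccc1CO[C@@H]1c2c(OCc3ccccc3)cc(OCc3ccccc3)c([C@@H]3c4c(OCc5ccccc5)cc(OCc5ccccc5)cc4O[C@H](c4ccc(OCc5ccccc5)cc4)[C@@H]3OC(=O)N(C(C)C)C(C)C)c2O[C@@H](c2ccc(OCc3ccccc3)cc2)[C@H]1OC(=O)N(C(C)C)C(C)C | intermediate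
23 | dimer bromide: 22 with Br at C8 of the middle unit | c1ccccc1CO[C@@H]1c2c(OCc3ccccc3)cc(OCc3ccccc3)c([C@@H]3c4c(OCc5ccccc5)cc(OCc5ccccc5)c(Br)c4O[C@H](c4ccc(OCc5ccccc5)cc4)[C@@H]3OC(=O)N(C(C)C)C(C)C)c2O[C@@H](c2ccc(OCc3ccccc3)cc2)[C@H]1OC(=O)N(C(C)C)C(C)C | intermediate
24 | aryllithium from 23 (Li at C8 of the middle unit) | c1ccccc1CO[C@@H]1c2c(OCc3ccccc3)cc(OCc3ccccc3)c([C@@H]3c4c(OCc5ccccc5)cc(OCc5ccccc5)c([Li])c4O[C@H](c4ccc(OCc5ccccc5)cc4)[C@@H]3OC(=O)N(C(C)C)C(C)C)c2O[C@@H](c2ccc(OCc3ccccc3)cc2)[C@H]1OC(=O)N(C(C)C)C(C)C | intermediate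
25 | dimer diaryl ketone: 23 with a 2,4-bis(benzyloxy)-6-fluorobenzoyl group in place of Br | c1ccccc1CO[C@@H]1c2c(OCc3ccccc3)cc(OCc3ccccc3)c([C@@H]3c4c(OCc5ccccc5)cc(OCc5ccccc5)c(C(=O)c5c(F)cc(OCc6ccccc6)cc5OCc5ccccc5)c4O[C@H](c4ccc(OCc5ccccc5)cc4)[C@@H]3OC(=O)N(C(C)C)C(C)C)c2O[C@@H](c2ccc(OCc3ccccc3)cc2)[C@H]1OC(=O)N(C(C)C)C(C)C | intermediate
26 | dilithio species of 8 (lithium alkoxide at C2; lithium in place of the pro-S hydrogen at the carbamate carbon) | [Li]O[C@H]([C@H]([Li])OC(=O)N(C(C)C)C(C)C)c1ccc(OCc2ccccc2)cc1 | intermediate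
27 | open-chain dilithium dialkoxide from 26 and 25 (both epimers at the tertiary carbinol carbon) | c1ccccc1CO[C@@H]1c2c(OCc3ccccc3)cc(OCc3ccccc3)c([C@@H]3c4c(OCc5ccccc5)cc(OCc5ccccc5)c(C(O[Li])(c5c(F)cc(OCc6ccccc6)cc5OCc5ccccc5)[C@H](OC(=O)N(C(C)C)C(C)C)[C@@H](O[Li])c5ccc(OCc6ccccc6)cc5)c4O[C@H](c4ccc(OCc5ccccc5)cc4)[C@@H]3OC(=O)N(C(C)C)C(C)C)c2O[C@@H](c2ccc(OCc3ccccc3)cc2)[C@H]1OC(=O)N(C(C)C)C(C)C | intermediate
28 | trimer carbinol: dimer of 22 joined at C8 of the middle unit to C4 of a top unit (4-hydroxy, 5,7-bis(benzyloxy), 2-[4-(benzyloxy)phenyl], 3-O-carbamate; C2 S, O3 cis to the C2 aryl; both C4 epimers) | c1ccccc1CO[C@@H]1c2c(OCc3ccccc3)cc(OCc3ccccc3)c([C@@H]3c4c(OCc5ccccc5)cc(OCc5ccccc5)c(C5(O)c6c(OCc7ccccc7)cc(OCc7ccccc7)cc6O[C@@H](c6ccc(OCc7ccccc7)cc6)[C@H]5OC(=O)N(C(C)C)C(C)C)c4O[C@H](c4ccc(OCc5ccccc5)cc4)[C@@H]3OC(=O)N(C(C)C)C(C)C)c2O[C@@H](c2ccc(OCc3ccccc3)cc2)[C@H]1OC(=O)N(C(C)C)C(C)C | intermediate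
29 | protected trimer: 28 with H at C4 of the top unit; top unit 2S,3S,4R, all-cis | c1ccccc1CO[C@@H]1c2c(OCc3ccccc3)cc(OCc3ccccc3)c([C@@H]3c4c(OCc5ccccc5)cc(OCc5ccccc5)c([C@H]5c6c(OCc7ccccc7)cc(OCc7ccccc7)cc6O[C@@H](c6ccc(OCc7ccccc7)cc6)[C@H]5OC(=O)N(C(C)C)C(C)C)c4O[C@H](c4ccc(OCc5ccccc5)cc4)[C@@H]3OC(=O)N(C(C)C)C(C)C)c2O[C@@H](c2ccc(OCc3ccccc3)cc2)[C@H]1OC(=O)N(C(C)C)C(C)C | intermediate
30 | deca-O-benzyl trimer triol: 29 with free hydroxyls at C3 of all three units | c1ccccc1CO[C@@H]1c2c(OCc3ccccc3)cc(OCc3ccccc3)c([C@@H]3c4c(OCc5ccccc5)cc(OCc5ccccc5)c([C@H]5c6c(OCc7ccccc7)cc(OCc7ccccc7)cc6O[C@@H](c6ccc(OCc7ccccc7)cc6)[C@H]5O)c4O[C@H](c4ccc(OCc5ccccc5)cc4)[C@@H]3O)c2O[C@@H](c2ccc(OCc3ccccc3)cc2)[C@H]1O | intermediate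
31 | target trimer CNP0159291.1 (top unit 2S,3S,4R all-cis; middle unit 2R,3R,4S all-cis; bottom unit 2S,3S,4R flavan-3,4-diol, 2,3-cis, 3,4-trans) | Oc1ccc([C@H]2Oc3c(c(O)cc(O)c3[C@H]3c4c(O)cc(O)cc4O[C@@H](c4ccc(O)cc4)[C@H]3O)[C@@H](c3c(O)cc(O)c4c3O[C@@H](c3ccc(O)cc3)[C@@H](O)[C@@H]4O)[C@H]2O)cc1 | target

Total step count: 19. Longest linear sequence: 15 steps (6 → 7 → 8 → 10 → 14 → 15 → 16 → 18 → 21 → 22 → 23 → 25 → 28 → 29 → 30 → 31).

Steps most likely to fail

Step 16 (key step). What may go wrong: β-elimination of the dilithio species, loss of configuration at the lithiated carbon during a slow addition to the crowded ketone, or migration of the carbamoyl group to a neighbouring alkoxide before the ring closes. The fallback makes the two bonds one after the other with the known reactions of step 8 instead of the one-pot dianion. Setting out from 10 and 25, silyl ether 10 would be lithiated with s-BuLi/(−)-sparteine in Et2O at −78 °C and added to 25, which should give the open-chain tertiary alcohol F1 after aqueous work-up. Bu4NF in THF, then KOt-Bu in DMPU at 45 °C, removes the silyl group and closes the pyran ring by SNAr, which comes back to the route at 28.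

Step 12. What may go wrong: the same processes as in step 16, here in the mirror-image series. Fallback, again by separate known steps: setting out from 9 and 18, 9 would be silylated (TBSCl, imidazole, DMF) to the (R)-silyl ether F2, lithiated with s-BuLi/(+)-sparteine and added to 18 to give the open-chain tertiary alcohol F3. Desilylation and SNAr closure (Bu4NF, THF; then KOt-Bu, DMPU, 45 °C) return to the route at 21.

Step 15. What may go wrong: slow acyl substitution at the doubly ortho-substituted ester by the crowded aryllithium, so that protonation of the aryllithium or its attack at the fluorinated carbon of the ester takes over. Fallback: a two-step ketone synthesis through the far more electrophilic aldehyde. Setting out from 23 and 4, bromine–lithium exchange (n-BuLi, THF, −78 °C) and addition to 4 should give the diaryl carbinol F4 as both epimers. Oxidation with Dess–Martin periodinane in CH2Cl2 returns to the route at 25.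

Further compounds
F1 | step 16 | open-chain adduct of lithiated 10 and 25 (tertiary alcohol, both epimers; O-silyl at C2 of the future top unit) | c1ccccc1CO[C@@H]1c2c(OCc3ccccc3)cc(OCc3ccccc3)c([C@@H]3c4c(OCc5ccccc5)cc(OCc5ccccc5)c(C(O)(c5c(F)cc(OCc6ccccc6)cc5OCc5ccccc5)[C@H](OC(=O)N(C(C)C)C(C)C)[C@@H](O[Si](C)(C)C(C)(C)C)c5ccc(OCc6ccccc6)cc5)c4O[C@H](c4ccc(OCc5ccccc5)cc4)[C@@H]3OC(=O)N(C(C)C)C(C)C)c2O[C@@H](c2ccc(OCc3ccccc3)cc2)[C@H]1OC(=O)N(C(C)C)C(C)C
F2 | step 12 | (R)-2-[4-(benzyloxy)phenyl]-2-[(tert-butyldimethylsilyl)oxy]ethyl N,N-diisopropylcarbamate | CC(C)(C)[Si](C)(C)O[C@@H](COC(=O)N(C(C)C)C(C)C)c1ccc(OCc2ccccc2)cc1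
F3 | step 12 | open-chain adduct of lithiated F2 and 18 (tertiary alcohol, both epimers; O-silyl at C2 of the future middle unit) | c1ccccc1CO[C@@H]1c2c(OCc3ccccc3)cc(OCc3ccccc3)c(C(O)(c3c(F)cc(OCc4ccccc4)cc3OCc3ccccc3)[C@@H](OC(=O)N(C(C)C)C(C)C)[C@H](O[Si](C)(C)C(C)(C)C)c3ccc(OCc4ccccc4)cc3)c2O[C@@H](c2ccc(OCc3ccccc3)cc2)[C@H]1OC(=O)N(C(C)C)C(C)C
F4 | step 15 | dimer diaryl carbinol: 25 with CH(OH) in place of the ketone C=O (both epimers) | c1ccccc1CO[C@@H]1c2c(OCc3ccccc3)cc(OCc3ccccc3)c([C@@H]3c4c(OCc5ccccc5)cc(OCc5ccccc5)c(C(O)c5c(F)cc(OCc6ccccc6)cc5OCc5ccccc5)c4O[C@H](c4ccc(OCc5ccccc5)cc4)[C@@H]3OC(=O)N(C(C)C)C(C)C)c2O[C@@H](c2ccc(OCc3ccccc3)cc2)[C@H]1OC(=O)N(C(C)C)C(C)C
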